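## Analysis of the target

The target consists of two rings joined by one CH2 group. Ring A is a cyclopentane with three contiguous stereocentres, C1' (the CH that carries the CH2 link, S), C2' (the C(CH3)(OH) carbon, R) and C5' (the CH that carries the isopropenyl group, R); the CH2 link is cis to the C2' hydroxyl and trans to the C5' isopropenyl group. Ring B is a dearomatised acylphloroglucinol, an enolised cyclohexane-1,3,5-trione with the isobutyryl group at C2, the CH2 link at C4 and a quaternary stereocentre C6 (methyl and prenyl, R in the tautomer drawn). C6 is separated from ring A by the CH2 group and two sp2 carbons, so neither ring can relay its configuration to the other, and each must be made enantiopure on its own before the two are joined. The sensitive groups are the tertiary alcohol, which sits β to the position where an aldehyde is needed for coupling and so invites retro-aldol cleavage and dehydration, the acid-sensitive isopropenyl and prenyl alkenes, and the acidic, chelating triketone. The difficulty lies in setting three adjacent centres on a small ring and then attaching that hindered ring to a polycarbonyl partner with no stereochemical link between the two halves. The strategy rests on the fact that C1' is flanked by C2' and C5': C1' and C5' are the α- and β-carbons of an enal, and C2', C3' and C4' are a three-carbon methyl ketone unit that bridges them.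

## Retrosynthetic reasoning

**Unmasking the alcohol.** The target 24 is taken back to its triethylsilyl ether 23. The tertiary hydroxyl is kept silylated until the end because, at the aldehyde stage that precedes the coupling, a free β-hydroxyl would open ring A by retro-aldol cleavage under amine catalysis.

**Joining the rings.** In 23 the bond between C4 of ring B and the exocyclic CH2 is cut. It is the only bond between the two stereochemical domains. C4 is the nucleophilic carbon of a vinylogous acid and the CH2 carbon can arrive as an aldehyde carbon. This gives aldehyde 13 and triketone 21. The forward reaction is a condensation followed at once by hydride transfer to the alkylidene 22, so no new stereocentre arises.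

**Ring B.** Triketone 21 is cut first at C1–C2, which gives the open-chain trioxo ester 20, and then at the bond that was C4–C5 of the ring, which gives the acyl donor 19 and diketone 18. The two carbonyl carbons that flank C6 are then the two carboxyl carbons of a disubstituted malonate, and the remaining three ring carbons and the isobutyryl side chain come from diketone 18. The malonate is the half-ester 17, reached from the prochiral diester 16 (from 14 and 15) by enzymatic desymmetrisation. The forward sequence must attach the acid arm of 17 (activated as 19) to the terminal carbon of 18 and the ester arm to its central carbon. That order turns the choice made by the enzyme into the R configuration at C6.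

**Ring A functional groups.** Aldehyde 13 is traced through 12, 11, 10 and 9 to the cyclopentane 8. The steps are: aldehyde from a primary silyl ether, the C4' methylene from a C(SO2Ph)2 carbon, the isopropenyl group from an acetyl group, and the two silyl ethers from the diol obtained by reducing the formyl group of 8. The acetyl and sulfonyl groups are the activating groups that make 8 accessible. The order is fixed by reactivity: the aldehyde is put away first, the ketone is methylenated before the reductive desulfonylation (which would otherwise attack it), and the methylenation uses a non-basic titanium reagent so that the β-sulfonyl ketone is not exposed to a basic ylide.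

**Ring A skeleton (key disconnection).** In 8 the bonds C5–C4 and C1–C2 are cut. This gives the oxo-enal 3, which supplies C1, C5, the formyl and the acetyl group, and the ketone 6, which supplies C2, C3, C4 and the methyl group. The forward reaction is a Michael addition of the carbanion of 6 to the iminium ion of 3, followed by an aldol closure of the resulting enamine onto the ketone of 6. One chiral secondary amine catalyst has to set C5 and let C1 and C2 settle.

**Precursors.** Enal 3 comes from oxidative opening of furan 1 through the Z-isomer 2. Ketone 6 comes from alkylation of disulfone 4 with chloroketone 5.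

## Alternatives that were turned down

Alternative 1: ring B closed last. Ring B is cut at the same two bonds as above, but with ring A already in place. The dianion of diketone A2 is C-acylated at its terminal α-CH2 (C6, on the ring A side) by acid chloride A3, and a Dieckmann closure of the internal diketone carbon onto the methyl ester gives A1, which is the same compound as 23.
- For: it avoids condensing a hindered, α-branched aldehyde with the triketone, and the late bond formations are ordinary carbonyl chemistry.
- Against: it says nothing about how the three stereocentres of ring A arise, so it needs a separate ring A synthesis anyway. It also puts the most valuable fragment into a dianion acylation, where the acidic product consumes base and the nucleophile is normally used in excess.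
- Comparison: on the coupling itself it is at least as safe as the chosen route. The chosen route instead places its key step where the stereochemical problem lies and couples the fragments in one step. Alternative 1 is kept as the fallback for that coupling.

Alternative 2: rhodium-catalysed isopropenyl addition and aldol closure. Ring A is cut at C5'–isopropenyl and C1'–C2'. The catalyst precursor is di-μ-hydroxidobis(cycloocta-1,5-diene)dirhodium A7, formula [Rh(cod)OH]2, used with a chiral bisphosphine. Transmetallation of boronate A6 with A7 gives an isopropenylrhodium species that adds to the β-carbon of keto enoate A5, and the rhodium enolate closes onto the methyl ketone to give ester A4.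
- For: the isopropenyl group is installed directly, with no sulfones to remove and no acetyl group to convert. Ring A at the oxidation level of 13 would be reached in roughly half the steps used here. On step economy this alternative is stronger.
- Against: the tandem reaction is best established for enones with aryl boron reagents. An enoate gives a less nucleophilic rhodium ester enolate, which can be protonated by the hydroxylic medium before it adds to the ketone. A 1,1-disubstituted alkenyl boronate is also prone to protodeboronation. All three centres are fixed in one kinetic event, and the carbinol centre cannot be corrected afterwards.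
- Comparison: the chosen route pays about four extra steps for a key step whose two elementary reactions are each well behaved and in which two of the three centres are self-correcting.

Alternative 3: (R)-linalool A10 mapped onto ring A by radical-cation cyclisation. Ring A is cut at C1'–C5'. The silyloxy aldehyde A9, made from A10, is condensed with a chiral imidazolidinone. One-electron oxidation gives an enamine radical cation that adds 5-exo to the trisubstituted alkene, and oxidation of the tertiary radical with loss of a proton gives A8, which is the same compound as 13.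
- For: every carbon of ring A and the carbinol configuration come from the chiral pool, and A8 is reached in very few steps. On step economy and on the carbinol centre this alternative is stronger than the chosen one.
- Against: the terminating step must choose between proton loss to the isopropenyl group, proton loss to the tetrasubstituted isomer, and capture of the cation by a nucleophile. The oxidant can attack the electron-rich alkene directly. The catalyst must work with or against the existing stereocentre. 5-Exo closures of this substitution pattern tend to give the 1,2-cis product, so C1' would need epimerisation, and C5' could not be corrected at all.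
- Comparison: the chosen route is longer, but each of its selectivity elements has a defined origin and no regiochemical termination problem arises.

Key step: step 3

Remark: pig liver esterase is assumed to hydrolyse the pro-S ester group of 16 and so give the (R)-half-ester 17. The sense and level of selection for a prenyl side chain must be confirmed, and the fallback to step 10 covers the other outcome.

Remark: compounds 21 to 24 are drawn and named as the enol tautomer of the target structure. They exist as equilibrating enol forms, which does not affect C6.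

## Route

Step 1
Reactants: 1 2-methylfuran
Product: 3 (E)-4-oxopent-2-enal, via (Z)-4-oxopent-2-enal 2 (not isolated)
Conditions: NBS, NaHCO3, acetone/H2O, −15 °C; then pyridine (cat.), rt
Reagents that add atoms: water, O
Why: Bromination at C5 of the furan and capture by water open the ring to the cis-4-oxo-enal (oxidative furan ring opening). Pyridine adds reversibly and isomerises the Z-alkene to the more stable E-isomer. No stereocentre is formed.

Step 2
Reactants: 4 bis(phenylsulfonyl)methane; 5 chloroacetone
Product: 6 4,4-bis(phenylsulfonyl)butan-2-one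
Conditions: NaH (1.0 equiv), DMF, 0 °C; 5, NaI (cat.), 0 °C → rt
Reagents that add atoms: none
Why: SN2 alkylation of the doubly sulfonyl-stabilised carbanion with an α-chloro ketone. The product is less acidic and more hindered than 4, which limits dialkylation, and one equivalent of base avoids E1cB loss of sulfinate from the β-sulfonyl ketone.

Step 3
Reactants: 3 (E)-4-oxopent-2-enal; 6 4,4-bis(phenylsulfonyl)butan-2-one
Product: 8 (1S,2R,5R)-5-acetyl-2-hydroxy-2-methyl-4,4-bis(phenylsulfonyl)cyclopentane-1-carbaldehyde, via open-chain Michael adduct 7 (not isolated)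
Conditions: (R)-2-[diphenyl(trimethylsilyloxy)methyl]pyrrolidine (20 mol %), PhCO2H (20 mol %), toluene, 0 °C → rt
Reagents that add atoms: none
Why: The amine condenses with the aldehyde of 3, which is more electrophilic than its ketone, to give an E,s-trans iminium ion; the carbanion of 6, formed at C4 as its only strongly acidic position, adds to the iminium β-carbon, which is the carbon bearing the acetyl group. The resulting enamine (7 as its catalyst-bound form) attacks the tethered methyl ketone in a 5-(enolexo)-exo-trig aldol that closes ring A, and hydrolysis releases 8 and the catalyst. The closest known reaction type is the amine-catalysed domino Michael–aldol (formal 3+2) reaction of enals with C–H acids that carry a ketone tether, which gives hydroxycyclopentane carbaldehydes. C5 is set by the catalyst: the diphenyl(silyloxy)methyl group of the (R)-amine shields one face of the iminium ion and the carbanion enters from the other, which corresponds to R. C1 is α to the formyl group and equilibrates through the enamine to the isomer with formyl trans to acetyl. C2 arises in a reversible aldol and should settle with the hydroxyl cis to the formyl group (methyl trans), helped by the internal hydrogen bond. The step needs attack β to the iminium carbon and not β to the ketone, which iminium activation secures; it needs the aldehyde enamine as the only aldol donor, which holds because this hindered amine condenses with aldehydes and not with ketones, so the ketone α-positions are not activated. It also needs the sulfonyl groups to stay in place, which the buffered, weakly basic medium favours.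

Step 4
Reactants: 8 (1S,2R,5R)-5-acetyl-2-hydroxy-2-methyl-4,4-bis(phenylsulfonyl)cyclopentane-1-carbaldehyde
Product: 9 1-[(1R,2R,3R)-3-hydroxy-2-(hydroxymethyl)-3-methyl-5,5-bis(phenylsulfonyl)cyclopentyl]ethan-1-one
Conditions: NaBH4, CH2Cl2/MeOH, −78 °C
Reagents that add atoms: none
Why: Chemoselective hydride reduction: at −78 °C borohydride reduces the aldehyde and leaves the hindered methyl ketone. This removes the β-hydroxy aldehyde, which is prone to retro-aldol cleavage, dehydration and epimerisation, before further handling.

Step 5
Reactants: 9 1-[(1R,2R,3R)-3-hydroxy-2-(hydroxymethyl)-3-methyl-5,5-bis(phenylsulfonyl)cyclopentyl]ethan-1-one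
Product: 10 1-[(1R,2R,3R)-3-methyl-5,5-bis(phenylsulfonyl)-3-(triethylsilyloxy)-2-{[(triethylsilyl)oxy]methyl}cyclopentyl]ethan-1-one
Conditions: Et3SiOTf (3 equiv), 2,6-lutidine, CH2Cl2, −78 → −20 °C
Reagents that add atoms: triethylsilyl trifluoromethanesulfonate, CC[Si](CC)(CC)OS(=O)(=O)C(F)(F)F
Why: Silyl ether formation with a silyl triflate and a hindered base covers both the primary and the tertiary hydroxyl. 2,6-Lutidine is too weak a base to enolise the ketone towards loss of sulfinate at this temperature.

Step 6
Reactants: 10 1-[(1R,2R,3R)-3-methyl-5,5-bis(phenylsulfonyl)-3-(triethylsilyloxy)-2-{[(triethylsilyl)oxy]methyl}cyclopentyl]ethan-1-one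
Product: 11 {[(1R,2R,3R)-1-methyl-4,4-bis(phenylsulfonyl)-3-(prop-1-en-2-yl)-2-{[(triethylsilyl)oxy]methyl}cyclopentyl]oxy}triethylsilane
Conditions: Cp2TiMe2 (3 equiv), toluene, 70 °C, dark
Reagents that add atoms: dimethyltitanocene Cp2TiMe2, [CH3-].[CH3-].[Ti+4].c1cc[cH-]c1.c1cc[cH-]c1
Why: Carbonyl methylenation by the titanium methylidene formed on heating Cp2TiMe2, through an oxatitanacyclobutane. No basic ylide is present, so the α-stereocentre and the β-sulfonyl groups, which would be lost by E1cB under ylide conditions, are preserved.

Step 7
Reactants: 11 {[(1R,2R,3R)-1-methyl-4,4-bis(phenylsulfonyl)-3-(prop-1-en-2-yl)-2-{[(triethylsilyl)oxy]methyl}cyclopentyl]oxy}triethylsilane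
Product: 12 {[(1R,2R,3R)-1-methyl-3-(prop-1-en-2-yl)-2-{[(triethylsilyl)oxy]methyl}cyclopentyl]oxy}triethylsilane
Conditions: Mg turnings (excess), MeOH/THF, 0 °C → rt
Reagents that add atoms: none
Why: Reductive desulfonylation by single-electron transfer from magnesium cleaves the two C–S bonds in turn and methanol protonates the carbanions, leaving a CH2 group. Isolated alkenes and silyl ethers are not reduced. If basic methanol partly cleaves the primary silyl ether, the resulting primary alcohol is oxidised to the same aldehyde in step 8.

Step 8
Reactants: 12 {[(1R,2R,3R)-1-methyl-3-(prop-1-en-2-yl)-2-{[(triethylsilyl)oxy]methyl}cyclopentyl]oxy}triethylsilane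
Product: 13 (1S,2R,5R)-2-methyl-5-(prop-1-en-2-yl)-2-(triethylsilyloxy)cyclopentane-1-carbaldehyde
Conditions: (COCl)2, DMSO, CH2Cl2, −78 → −40 °C; Et3N, −78 → 0 °C
Reagents that add atoms: none
Why: Under Swern conditions a primary triethylsilyl ether is cleaved by the chlorosulfonium salt and oxidised directly to the aldehyde, while the tertiary silyl ether is inert. Low temperature and short contact with Et3N protect the α-stereocentre.

Step 9
Reactants: 14 dimethyl methylmalonate; 15 1-bromo-3-methylbut-2-ene
Product: 16 dimethyl 2-methyl-2-(3-methylbut-2-en-1-yl)propanedioate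
Conditions: NaH, THF, 0 °C; 15, 0 °C → rt
Reagents that add atoms: none
Why: SN2 alkylation of a malonate enolate with an allylic bromide. Only one acidic hydrogen is present, so the prochiral diester forms cleanly.

Step 10
Reactants: 16 dimethyl 2-methyl-2-(3-methylbut-2-en-1-yl)propanedioate
Product: 17 (R)-3-methoxy-2-methyl-2-(3-methylbut-2-en-1-yl)-3-oxopropanoic acid
Conditions: pig liver esterase, phosphate buffer pH 7.5/DMSO (9:1), 25 °C, pH-stat (1 M NaOH); then HCl to pH 2
Reagents that add atoms: water, O
Why: Enzymatic desymmetrisation of a prochiral disubstituted malonate: the esterase hydrolyses one of the two enantiotopic ester groups and thereby creates the quaternary stereocentre. The monoanion formed is not a substrate, so hydrolysis stops at the half-ester.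

Step 11
Reactants: 17 (R)-3-methoxy-2-methyl-2-(3-methylbut-2-en-1-yl)-3-oxopropanoic acid; 18 5-methylhexane-2,4-dione
Product: 20 methyl (R)-2,8-dimethyl-2-(3-methylbut-2-en-1-yl)-3,5,7-trioxononanoate, via acyl imidazole 19 (not isolated)
Conditions: 17, CDI, THF, rt; then added to 18 (3 equiv) / LiN(iPr)2 (6 equiv), THF, −78 → −20 °C; aq. NH4Cl
Reagents that add atoms: none
Why: CDI activates the acid without HCl, which spares the prenyl group. The dianion of 18 reacts at its more basic terminal carbon (Claisen-type γ-acylation of a 1,3-diketone dianion), and the excess dianion takes up the acidic proton of the product. The quaternary centre cannot enolise and is carried through unchanged.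

Step 12
Reactants: 20 methyl (R)-2,8-dimethyl-2-(3-methylbut-2-en-1-yl)-3,5,7-trioxononanoate
Product: 21 (R)-3,5-dihydroxy-6-methyl-6-(3-methylbut-2-en-1-yl)-2-(2-methylpropanoyl)cyclohexa-2,4-dien-1-one
Conditions: NaOMe (3 equiv), MeOH, 60 °C; then 1 M HCl, 0 °C
Reagents that add atoms: none
Why: Dieckmann-type intramolecular C-acylation: C6 of 20, between the two distal carbonyls, attacks the methyl ester and closes the six-membered ring. O-Acylation to a pyranone is reversible under methoxide, and the stabilised triketone anion draws the equilibrium to 21. Because the acid arm of 17 ends up bonded to ring carbon C4 and the ester arm to ring carbon C2, C6 has the R configuration.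

Step 13
Reactants: 13 (1S,2R,5R)-2-methyl-5-(prop-1-en-2-yl)-2-(triethylsilyloxy)cyclopentane-1-carbaldehyde; 21 (R)-3,5-dihydroxy-6-methyl-6-(3-methylbut-2-en-1-yl)-2-(2-methylpropanoyl)cyclohexa-2,4-dien-1-one
Product: 23 (R)-3,5-dihydroxy-6-methyl-6-(3-methylbut-2-en-1-yl)-4-{[(1S,2R,5R)-2-methyl-5-(prop-1-en-2-yl)-2-(triethylsilyloxy)cyclopentyl]methyl}-2-(2-methylpropanoyl)cyclohexa-2,4-dien-1-one, via alkylidene triketone 22 (not isolated)
Conditions: Hantzsch ester (1.2 equiv), L-proline (20 mol %), CH2Cl2, rt
Reagents that add atoms: none
Why: Three-component reductive alkylation: Knoevenagel condensation of the acidic C4–H of 21 with the aldehyde gives the electron-poor alkylidene 22, which takes up hydride from the dihydropyridine faster than a second molecule of 21 can add. No stereocentre is formed, and the silyl ether blocks retro-aldol opening of ring A.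

Step 14
Reactants: 23 (R)-3,5-dihydroxy-6-methyl-6-(3-methylbut-2-en-1-yl)-4-{[(1S,2R,5R)-2-methyl-5-(prop-1-en-2-yl)-2-(triethylsilyloxy)cyclopentyl]methyl}-2-(2-methylpropanoyl)cyclohexa-2,4-dien-1-one
Product: 24 (R)-3,5-dihydroxy-4-{[(1S,2R,5R)-2-hydroxy-2-methyl-5-(prop-1-en-2-yl)cyclopentyl]methyl}-6-methyl-6-(3-methylbut-2-en-1-yl)-2-(2-methylpropanoyl)cyclohexa-2,4-dien-1-one
Conditions: HF·pyridine, pyridine, THF, 0 °C → rt
Reagents that add atoms: none
Why: Fluoride-driven cleavage of the tertiary silyl ether under buffered conditions. This avoids strong acid, which could ionise the tertiary alcohol or cyclise an alkene onto an enol oxygen.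

## Compound list

1 | 2-methylfuran | Cc1ccco1 | starting material
2 | (Z)-4-oxopent-2-enal | CC(=O)/C=C\C=O | intermediate
3 | (E)-4-oxopent-2-enal | CC(=O)/C=C/C=O | intermediate
4 | bis(phenylsulfonyl)methane | O=S(=O)(CS(=O)(=O)c1ccccc1)c1ccccc1 | starting material
5 | chloroacetone | CC(=O)CCl | starting material
6 | 4,4-bis(phenylsulfonyl)butan-2-one | CC(=O)CC(S(=O)(=O)c1ccccc1)S(=O)(=O)c1ccccc1 | intermediate
7 | (R)-3-acetyl-6-oxo-4,4-bis(phenylsulfonyl)heptanal (open-chain Michael adduct, present as its enamine with the catalyst) | CC(=O)[C@@H](CC=O)C(CC(C)=O)(S(=O)(=O)c1ccccc1)S(=O)(=O)c1ccccc1 | intermediate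
8 | (1S,2R,5R)-5-acetyl-2-hydroxy-2-methyl-4,4-bis(phenylsulfonyl)cyclopentane-1-carbaldehyde | CC(=O)[C@@H]1C(S(=O)(=O)c2ccccc2)(S(=O)(=O)c2ccccc2)C[C@@](C)(O)[C@H]1C=O | intermediate
9 | 1-[(1R,2R,3R)-3-hydroxy-2-(hydroxymethyl)-3-methyl-5,5-bis(phenylsulfonyl)cyclopentyl]ethan-1-one | CC(=O)[C@@H]1C(S(=O)(=O)c2ccccc2)(S(=O)(=O)c2ccccc2)C[C@@](C)(O)[C@H]1CO | intermediate
10 | 1-[(1R,2R,3R)-3-methyl-5,5-bis(phenylsulfonyl)-3-(triethylsilyloxy)-2-{[(triethylsilyl)oxy]methyl}cyclopentyl]ethan-1-one | CC(=O)[C@@H]1C(S(=O)(=O)c2ccccc2)(S(=O)(=O)c2ccccc2)C[C@@](C)(O[Si](CC)(CC)CC)[C@H]1CO[Si](CC)(CC)CC | intermediate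
11 | {[(1R,2R,3R)-1-methyl-4,4-bis(phenylsulfonyl)-3-(prop-1-en-2-yl)-2-{[(triethylsilyl)oxy]methyl}cyclopentyl]oxy}triethylsilane | C=C(C)[C@@H]1C(S(=O)(=O)c2ccccc2)(S(=O)(=O)c2ccccc2)C[C@@](C)(O[Si](CC)(CC)CC)[C@H]1CO[Si](CC)(CC)CC | intermediate
12 | {[(1R,2R,3R)-1-methyl-3-(prop-1-en-2-yl)-2-{[(triethylsilyl)oxy]methyl}cyclopentyl]oxy}triethylsilane | C=C(C)[C@@H]1CC[C@@](C)(O[Si](CC)(CC)CC)[C@H]1CO[Si](CC)(CC)CC | intermediate
13 | (1S,2R,5R)-2-methyl-5-(prop-1-en-2-yl)-2-(triethylsilyloxy)cyclopentane-1-carbaldehyde | C=C(C)[C@@H]1CC[C@@](C)(O[Si](CC)(CC)CC)[C@H]1C=O | intermediate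
14 | dimethyl methylmalonate | COC(=O)C(C)C(=O)OC | starting material
15 | 1-bromo-3-methylbut-2-ene (prenyl bromide) | CC(C)=CCBr | starting material
16 | dimethyl 2-methyl-2-(3-methylbut-2-en-1-yl)propanedioate | COC(=O)C(C)(CC=C(C)C)C(=O)OC | intermediate
17 | (R)-3-methoxy-2-methyl-2-(3-methylbut-2-en-1-yl)-3-oxopropanoic acid | OC(=O)[C@@](C)(CC=C(C)C)C(=O)OC | intermediate
18 | 5-methylhexane-2,4-dione | CC(=O)CC(=O)C(C)C | starting material
19 | methyl (R)-2-(1H-imidazole-1-carbonyl)-2,5-dimethylhex-4-enoate | O=C(n1ccnc1)[C@@](C)(CC=C(C)C)C(=O)OC | intermediate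
20 | methyl (R)-2,8-dimethyl-2-(3-methylbut-2-en-1-yl)-3,5,7-trioxononanoate | O=C(CC(=O)CC(=O)C(C)C)[C@@](C)(CC=C(C)C)C(=O)OC | intermediate
21 | (R)-3,5-dihydroxy-6-methyl-6-(3-methylbut-2-en-1-yl)-2-(2-methylpropanoyl)cyclohexa-2,4-dien-1-one | OC1=CC(O)=C(C(=O)C(C)C)C(=O)[C@]1(C)CC=C(C)C | intermediate
22 | Knoevenagel adduct: 3-hydroxy-6-methyl-6-(3-methylbut-2-en-1-yl)-2-(2-methylpropanoyl)cyclohex-2-ene-1,5-dione carrying at C4 the exocyclic methylidene derived from the formyl carbon of 13; ring A and C6 configured as in 23, alkene geometry undefined | C=C(C)[C@@H]1CC[C@@](C)(O[Si](CC)(CC)CC)[C@H]1C=C1C(=O)[C@@](C)(CC=C(C)C)C(=O)C(C(=O)C(C)C)=C1O | intermediate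
23 | (R)-3,5-dihydroxy-6-methyl-6-(3-methylbut-2-en-1-yl)-4-{[(1S,2R,5R)-2-methyl-5-(prop-1-en-2-yl)-2-(triethylsilyloxy)cyclopentyl]methyl}-2-(2-methylpropanoyl)cyclohexa-2,4-dien-1-one | C=C(C)[C@@H]1CC[C@@](C)(O[Si](CC)(CC)CC)[C@H]1CC1=C(O)[C@@](C)(CC=C(C)C)C(=O)C(C(=O)C(C)C)=C1O | intermediate
24 | (R)-3,5-dihydroxy-4-{[(1S,2R,5R)-2-hydroxy-2-methyl-5-(prop-1-en-2-yl)cyclopentyl]methyl}-6-methyl-6-(3-methylbut-2-en-1-yl)-2-(2-methylpropanoyl)cyclohexa-2,4-dien-1-one | C=C(C)[C@@H]1CC[C@@](C)(O)[C@H]1CC1=C(O)[C@@](C)(CC=C(C)C)C(=O)C(C(=O)C(C)C)=C1O | target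

## Step count and least certain steps

Total: 14 steps. Longest linear sequence: 9 steps (step 1 or 2, then steps 3 to 8, 13 and 14). The ring B branch (steps 9 to 12) joins at step 13.

**Step 3 (key step).**
- What may go wrong: slow or reversible addition of a hindered tertiary carbanion to a β-acyl iminium ion; E1cB loss of benzenesulfinate from 6 or 8; dehydration of the aldol to a cyclopentene carbaldehyde; incomplete equilibration at C2; slow erosion of enantiopurity by enolisation at C5. The sense of induction follows the steric shielding model and has to be confirmed on 8; the antipodal amine is equally available.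
- Fallback: it sets out from 3 and 4 and attaches the ketone tether after the Michael step. The unhindered parent disulfone 4 is added to 3 with the same (R)-amine catalyst to give (R)-3-acetyl-4,4-bis(phenylsulfonyl)butanal F1. This is acetalised in the same flask (HC(OMe)3, cat. TsOH, MeOH) to (R)-3-[bis(phenylsulfonyl)methyl]-5,5-dimethoxypentan-2-one F2. The remaining acidic C–H is alkylated with 5 (Cs2CO3, DMF) to (R)-3-(2,2-dimethoxyethyl)-4,4-bis(phenylsulfonyl)heptane-2,6-dione F3. Mild aqueous acid releases 7, which is closed with pyrrolidinium acetate. The fallback comes back to the route at 8.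

**Step 13.**
- What may go wrong: sluggish condensation of the α-branched, β-silyloxy aldehyde; β-elimination of the silyloxy group or epimerisation at C1' through the enamine; addition of a second molecule of 21 to the alkylidene.
- Fallback: ring B is built last. It sets out from 12. Selective cleavage of the primary silyl ether (pyridinium tosylate, MeOH, 0 °C) gives [(1R,2R,5R)-2-methyl-5-(prop-1-en-2-yl)-2-(triethylsilyloxy)cyclopentyl]methanol F4. I2, PPh3 and imidazole give triethyl{[(1R,2S,3R)-2-(iodomethyl)-1-methyl-3-(prop-1-en-2-yl)cyclopentyl]oxy}silane F5. Alkylation of the dianion of 18 at its terminal carbon gives 2-methyl-7-[(1S,2R,5R)-2-methyl-5-(prop-1-en-2-yl)-2-(triethylsilyloxy)cyclopentyl]heptane-3,5-dione F6. Its dianion is acylated at C6 with 19 to methyl (2R)-2,8-dimethyl-2-(3-methylbut-2-en-1-yl)-4-{[(1S,2R,5R)-2-methyl-5-(prop-1-en-2-yl)-2-(triethylsilyloxy)cyclopentyl]methyl}-3,5,7-trioxononanoate F7, and NaOMe in MeOH closes ring B. The fallback comes back at 23.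

**Step 6.**
- What may go wrong: enolisation of the hindered ketone by the titanium methylidene in place of cycloaddition, or thermal loss of sulfinate.
- Fallback: a Peterson sequence that also removes the sulfones before any alkene exists. It sets out from 10. Me3SiCH2MgCl with CeCl3 (THF, −78 °C) gives 2-[(1R,2R,3R)-3-methyl-5,5-bis(phenylsulfonyl)-3-(triethylsilyloxy)-2-{[(triethylsilyl)oxy]methyl}cyclopentyl]-1-(trimethylsilyl)propan-2-ol F8. Mg in MeOH gives 2-[(1R,2R,3R)-3-methyl-3-(triethylsilyloxy)-2-{[(triethylsilyl)oxy]methyl}cyclopentyl]-1-(trimethylsilyl)propan-2-ol F9. KH in THF then eliminates to the alkene. Desulfonylation comes before the base step so that the alkoxide cannot fragment with loss of sulfinate. The fallback comes back at 12.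

**Step 10.**
- What may go wrong: low or opposite enantiotopic group selection by the esterase for a prenyl substituent.
- Fallback: classical resolution. It sets out from 16. One equivalent of KOH in MeOH gives racemic 3-methoxy-2-methyl-2-(3-methylbut-2-en-1-yl)-3-oxopropanoic acid F10. Crystallisation with 1-phenylethylamine gives 1-phenylethylammonium (R)-3-methoxy-2-methyl-2-(3-methylbut-2-en-1-yl)-3-oxopropanoate F11; the amine is used as the enantiomer that gives the less soluble salt of the (R)-acid. Acidification brings the route back at 17.

**Step 11.**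
- What may go wrong: attack of the dianion on the methyl ester in place of the hindered acyl imidazole, O-acylation, or quenching of the dianion by the acidic product.
- Fallback: aldol addition and oxidation in place of acylation. It sets out from 17 by way of its acyl imidazole 19, prepared with CDI as in step 11. NaBH4 in THF/H2O at 0 °C reduces 19 to methyl (R)-2-(hydroxymethyl)-2,5-dimethylhex-4-enoate F12 and leaves the hindered methyl ester. Dess–Martin oxidation gives methyl (R)-2-formyl-2,5-dimethylhex-4-enoate F13. The dianion of 18 adds to this non-enolisable aldehyde to give methyl (2R)-3-hydroxy-2,8-dimethyl-2-(3-methylbut-2-en-1-yl)-5,7-dioxononanoate F14, and Swern oxidation brings the route back at 20.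

## Further compounds

F1 | step 3 | (R)-3-acetyl-4,4-bis(phenylsulfonyl)butanal | CC(=O)[C@@H](CC=O)C(S(=O)(=O)c1ccccc1)S(=O)(=O)c1ccccc1
F2 | step 3 | (R)-3-[bis(phenylsulfonyl)methyl]-5,5-dimethoxypentan-2-one | CC(=O)[C@@H](CC(OC)OC)C(S(=O)(=O)c1ccccc1)S(=O)(=O)c1ccccc1
F3 | step 3 | (R)-3-(2,2-dimethoxyethyl)-4,4-bis(phenylsulfonyl)heptane-2,6-dione | CC(=O)[C@@H](CC(OC)OC)C(CC(C)=O)(S(=O)(=O)c1ccccc1)S(=O)(=O)c1ccccc1
F4 | step 13 | [(1R,2R,5R)-2-methyl-5-(prop-1-en-2-yl)-2-(triethylsilyloxy)cyclopentyl]methanol | C=C(C)[C@@H]1CC[C@@](C)(O[Si](CC)(CC)CC)[C@H]1CO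
F5 | step 13 | triethyl{[(1R,2S,3R)-2-(iodomethyl)-1-methyl-3-(prop-1-en-2-yl)cyclopentyl]oxy}silane | C=C(C)[C@@H]1CC[C@@](C)(O[Si](CC)(CC)CC)[C@H]1CI
F6 | step 13 | 2-methyl-7-[(1S,2R,5R)-2-methyl-5-(prop-1-en-2-yl)-2-(triethylsilyloxy)cyclopentyl]heptane-3,5-dione | C=C(C)[C@@H]1CC[C@@](C)(O[Si](CC)(CC)CC)[C@H]1CCC(=O)CC(=O)C(C)C
F7 | step 13 | methyl (2R)-2,8-dimethyl-2-(3-methylbut-2-en-1-yl)-4-{[(1S,2R,5R)-2-methyl-5-(prop-1-en-2-yl)-2-(triethylsilyloxy)cyclopentyl]methyl}-3,5,7-trioxononanoate | C=C(C)[C@@H]1CC[C@@](C)(O[Si](CC)(CC)CC)[C@H]1CC(C(=O)CC(=O)C(C)C)C(=O)[C@@](C)(CC=C(C)C)C(=O)OC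
F8 | step 6 | 2-[(1R,2R,3R)-3-methyl-5,5-bis(phenylsulfonyl)-3-(triethylsilyloxy)-2-{[(triethylsilyl)oxy]methyl}cyclopentyl]-1-(trimethylsilyl)propan-2-ol (carbinol epimers) | C[Si](C)(C)CC(C)(O)[C@@H]1C(S(=O)(=O)c2ccccc2)(S(=O)(=O)c2ccccc2)C[C@@](C)(O[Si](CC)(CC)CC)[C@H]1CO[Si](CC)(CC)CC
F9 | step 6 | 2-[(1R,2R,3R)-3-methyl-3-(triethylsilyloxy)-2-{[(triethylsilyl)oxy]methyl}cyclopentyl]-1-(trimethylsilyl)propan-2-ol (carbinol epimers) | C[Si](C)(C)CC(C)(O)[C@@H]1CC[C@@](C)(O[Si](CC)(CC)CC)[C@H]1CO[Si](CC)(CC)CC
F10 | step 10 | racemic 3-methoxy-2-methyl-2-(3-methylbut-2-en-1-yl)-3-oxopropanoic acid | COC(=O)C(C)(CC=C(C)C)C(=O)O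
F11 | step 10 | 1-phenylethylammonium (R)-3-methoxy-2-methyl-2-(3-methylbut-2-en-1-yl)-3-oxopropanoate (the structure does not show the hand of the amine) | CC([NH3+])c1ccccc1.[O-]C(=O)[C@@](C)(CC=C(C)C)C(=O)OC
F12 | step 11 | methyl (R)-2-(hydroxymethyl)-2,5-dimethylhex-4-enoate | OC[C@@](C)(CC=C(C)C)C(=O)OC
F13 | step 11 | methyl (R)-2-formyl-2,5-dimethylhex-4-enoate | O=C[C@@](C)(CC=C(C)C)C(=O)OC
F14 | step 11 | methyl (2R)-3-hydroxy-2,8-dimethyl-2-(3-methylbut-2-en-1-yl)-5,7-dioxononanoate (carbinol epimers) | OC(CC(=O)CC(=O)C(C)C)[C@@](C)(CC=C(C)C)C(=O)OC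
A1 | alternative 1 | (R)-3,5-dihydroxy-6-methyl-6-(3-methylbut-2-en-1-yl)-4-{[(1S,2R,5R)-2-methyl-5-(prop-1-en-2-yl)-2-(triethylsilyloxy)cyclopentyl]methyl}-2-(2-methylpropanoyl)cyclohexa-2,4-dien-1-one | C=C(C)[C@@H]1CC[C@@](C)(O[Si](CC)(CC)CC)[C@H]1CC1=C(O)[C@@](C)(CC=C(C)C)C(=O)C(C(=O)C(C)C)=C1O
A2 | alternative 1 | 2-methyl-7-[(1S,2R,5R)-2-methyl-5-(prop-1-en-2-yl)-2-(triethylsilyloxy)cyclopentyl]heptane-3,5-dione | C=C(C)[C@@H]1CC[C@@](C)(O[Si](CC)(CC)CC)[C@H]1CCC(=O)CC(=O)C(C)C
A3 | alternative 1 | methyl (S)-2-(chlorocarbonyl)-2,5-dimethylhex-4-enoate | O=C(Cl)[C@@](C)(CC=C(C)C)C(=O)OC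
A4 | alternative 2 | methyl (1S,2R,5R)-2-hydroxy-2-methyl-5-(prop-1-en-2-yl)cyclopentane-1-carboxylate | C=C(C)[C@@H]1CC[C@@](C)(O)[C@H]1C(=O)OC
A5 | alternative 2 | methyl (E)-6-oxohept-2-enoate | COC(=O)/C=C/CCC(C)=O
A6 | alternative 2 | 4,4,5,5-tetramethyl-2-(prop-1-en-2-yl)-1,3,2-dioxaborolane | C=C(C)B1OC(C)(C)C(C)(C)O1
A7 | alternative 2 | [Rh(cod)OH]2, di-μ-hydroxidobis(cycloocta-1,5-diene)dirhodium | [OH-].[OH-].[Rh+].[Rh+].C1=CCCC=CCC1.C1=CCCC=CCC1
A8 | alternative 3 | (1S,2R,5R)-2-methyl-5-(prop-1-en-2-yl)-2-(triethylsilyloxy)cyclopentane-1-carbaldehyde | C=C(C)[C@@H]1CC[C@@](C)(O[Si](CC)(CC)CC)[C@H]1C=O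
A9 | alternative 3 | (R)-3,7-dimethyl-3-(triethylsilyloxy)oct-6-enal | CC(C)=CCC[C@@](C)(O[Si](CC)(CC)CC)CC=O
A10 | alternative 3 | (R)-linalool, (R)-3,7-dimethylocta-1,6-dien-3-ol | CC(C)=CCC[C@@](C)(O)C=C
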